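**Plan**
- Retrosynthesis: remove the C11=C13 methylene and both acetates; cut C1–C5 (transannular radical closure); cut C5–C6 (macrocyclic Negishi coupling on a 1,1-dibromoalkene); cut C1–C2 together with C10–CH3 (nickel-catalysed alkylative ynal cyclisation); cut C9–C10 (acetylide/epoxide); cut C11'–C3 and C11'–C13' (Michael addition and alkylation of the lower lactone enolate).
- Forward order: lower cyclohexene by aldol condensation on a chiral butyrolactone; C11' made quaternary; upper trans-lactone joined through the alkyne; cyclopentane with the tetrasubstituted C1=C10 alkene; ten-membered ring; then the norbornene cyclopentene and the cycloheptane together.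
- Enabling feature: the C1–C5 bond belongs both to the seven-membered ring (C1, C5–C10) and to the cyclopentene (C1–C5) of the norbornene. Without it, C1–C10 form a ten-membered 1(10),4-diene bridged by C13'–C11', in which a radical at C5 is 5-exo to C1.
- Stereochemistry: C4' from (R)-citronellic acid; C7'/C8' from (5R)-menthyloxyfuranone; C10' by convex-face Grignard addition; C11' by convex-face Michael addition onto the enolate that already carries C13'; C3 from a lactate-derived nitroalkene; C2 and the alkene geometry from the nickel cyclisation; C7/C8 from (S)-5-(hydroxymethyl)butenolide; C1 by the bridge; C10 by hydrogen-atom transfer.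

Key step: step 30

Numbering and abbreviations: guaianolide numbering C1–C15 for the upper half, primed numbers for the lower half, C13' being the CH2 between C11' and C1. TBS = tert-butyldimethylsilyl, TES = triethylsilyl.
Assumption: addition to nitroalkene 18 follows the Felkin–Anh-type transition state (silyloxy group anti to the nucleophile, hydrogen eclipsing the alkene). If the opposite sense were found, the (S)-lactate series would be used; the C4 carbinol centre is erased in step 26 either way.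

**Part A – ketone for the lower side chain**

Step 1
Reactants: 1 (R)-citronellic acid
Product: 2 (3R)-6-hydroxy-3-methylhexanoic acid
Conditions: O3, CH2Cl2/MeOH, −78 °C; then NaBH4, −78 °C → rt
Reagents that add atoms: ozone [O-][O+]=O
Why: Ozonolysis with reductive work-up cleaves the trisubstituted alkene to the primary alcohol and leaves the carboxylate and the future C4' centre untouched.

Step 2
Reactants: 2 (3R)-6-hydroxy-3-methylhexanoic acid
Product: 3 (4R)-7-hydroxy-4-methylheptan-2-one
Conditions: MeLi (3.3 equiv), THF, 0 °C → rt; aq. NH4Cl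
Reagents that add atoms: methyllithium [Li]C
Why: Addition of methyllithium to the lithium carboxylate stops at the gem-dialkoxide and gives the methyl ketone on hydrolysis (ketone synthesis from a carboxylic acid).

Step 3
Reactants: 3 (4R)-7-hydroxy-4-methylheptan-2-one
Product: 4 (4R)-7-(TBS-oxy)-4-methylheptan-2-one
Conditions: t-BuMe2SiCl, imidazole, DMF, rt
Reagents that add atoms: tert-butyldimethylsilyl chloride CC(C)(C)[Si](C)(C)Cl
Why: Imidazole-promoted silylation protects the primary alcohol that becomes the C1' acetate at the end.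

**Part B – lower lactone**

Step 4
Reactants: 5 (5R)-5-[(1R,2S,5R)-menthyloxy]furan-2(5H)-one; 6 1,3-dithiane
Product: 7 (4R,5R)-4-(1,3-dithian-2-yl)-5-(menthyloxy)dihydrofuran-2(3H)-one
Conditions: 6, n-BuLi, THF, −30 °C; DMPU; then 5, −78 °C; aq. NH4Cl
Reagents that add atoms: none
Why: Michael addition of the lithiated dithiane (formyl anion equivalent) to the chiral butenolide occurs anti to the menthyloxy group and fixes C7' in absolute terms.

Step 5
Reactants: 4 (4R)-7-(TBS-oxy)-4-methylheptan-2-one; 7 dithianyl menthyloxy lactone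
Product: 9 trans-4-dithianyl-5-(2-oxoalkyl) lactone, via enol silane 8 (not isolated)
Conditions: 4, LiN(i-Pr)2, Me3SiCl, THF, −78 °C; then 7, Me3SiOTf, CH2Cl2, −78 → −30 °C
Reagents that add atoms: chlorotrimethylsilane C[Si](C)(C)Cl (kept only in 8)
Why: Kinetic enol silane formation at the methyl group is followed by a Mukaiyama-type substitution at the acetal carbon, C9' entering trans to the dithianyl group so that C8' is set from C7'.

Step 6
Reactants: 9 trans-4-dithianyl-5-(2-oxoalkyl) lactone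
Product: 10 (2S,3R)-2-[(4R)-7-(TBS-oxy)-4-methyl-2-oxoheptyl]-5-oxotetrahydrofuran-3-carbaldehyde
Conditions: MeI, CaCO3, MeCN/H2O, 45 °C
Reagents that add atoms: water O
Why: S-alkylative hydrolysis of the dithioacetal unmasks the C6' aldehyde without touching lactone, ketone or silyl ether.

Step 7
Reactants: 10 keto aldehyde lactone
Product: 11 cis-fused enone lactone (3aR,7aS)
Conditions: piperidine, AcOH, benzene, 4 Å sieves, 60 °C
Reagents that add atoms: none
Why: Amine-catalysed intramolecular aldol condensation of the ketone α-carbon C5' onto the C6' aldehyde closes the cyclohexenone, the α-formyl centre C7' epimerising so that the more stable cis-fused bicycle forms.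

Step 8
Reactants: 11 cis-fused enone lactone
Product: 12 tertiary allylic alcohol (3aR,6R,7aS)
Conditions: MeMgBr, THF, −78 °C
Reagents that add atoms: methylmagnesium bromide C[Mg]Br
Why: Grignard 1,2-addition to the enone carbonyl from the convex face of the cis-fused bicycle (anti to the lactone ring) sets C10'; the ketone reacts much faster than the lactone at this temperature.

Step 9
Reactants: 12 tertiary allylic alcohol
Product: 13 lower lactone (C10' OTES and C1' OTBS)
Conditions: Et3SiOTf, 2,6-lutidine, CH2Cl2, −78 → 0 °C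
Reagents that add atoms: triethylsilyl trifluoromethanesulfonate CC[Si](CC)(CC)OS(=O)(=O)C(F)(F)F
Why: Silyl triflate silylation masks the hindered tertiary alcohol before enolate chemistry.

**Part C – nitroalkene**

Step 10
Reactants: 14 methyl (R)-lactate
Product: 15 methyl (R)-2-(TES-oxy)propanoate
Conditions: Et3SiCl, imidazole, DMF, 0 °C
Reagents that add atoms: chlorotriethylsilane CC[Si](Cl)(CC)CC
Why: Standard silyl ether formation; the bulky non-chelating silyloxy group is the later stereocontrol element.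

Step 11
Reactants: 15 methyl (R)-2-(TES-oxy)propanoate
Product: 16 (R)-2-(TES-oxy)propanal
Conditions: i-Bu2AlH, CH2Cl2, −78 °C; Rochelle salt work-up
Reagents that add atoms: none
Why: Partial ester reduction through the stable tetrahedral aluminate gives the aldehyde without epimerisation.

Step 12
Reactants: 16 (R)-2-(TES-oxy)propanal
Product: 18 (R,E)-triethyl[(4-nitrobut-3-en-2-yl)oxy]silane, via nitroaldol adduct 17 (not isolated)
Conditions: MeNO2, tetramethylguanidine (cat.), THF, 0 °C; then MsCl, Et3N, CH2Cl2, −20 °C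
Reagents that add atoms: nitromethane C[N+](=O)[O-]
Why: Henry addition followed by mesylation and E1cB elimination gives the (E)-nitroalkene that carries C2, C3, C4 and C15.

**Part D – upper epoxy ester**

Step 13
Reactants: 19 (S)-5-(hydroxymethyl)furan-2(5H)-one
Product: 20 (S)-5-[(TBS-oxy)methyl]furan-2(5H)-one
Conditions: t-BuMe2SiCl, imidazole, CH2Cl2, rt
Reagents that add atoms: tert-butyldimethylsilyl chloride CC(C)(C)[Si](C)(C)Cl
Why: Silylation gives the bulky C9 substituent needed for facial control in the next step.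

Step 14
Reactants: 20 (S)-5-[(TBS-oxy)methyl]furan-2(5H)-one
Product: 21 (4R,5S)-4-(hydroxymethyl)-5-[(TBS-oxy)methyl]dihydrofuran-2(3H)-one
Conditions: MeOH (solvent), benzophenone (0.1 equiv), hν (350 nm), rt
Reagents that add atoms: methanol CO
Why: Sensitised photochemical conjugate addition of the hydroxymethyl radical occurs anti to the C8 substituent, setting the trans C7/C8 relationship and introducing C6.

Step 15
Reactants: 21 hydroxymethyl lactone
Product: 22 (4S,5S)-4-(chloromethyl)-5-[(TBS-oxy)methyl]dihydrofuran-2(3H)-one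
Conditions: PPh3, CCl4, CH2Cl2, 40 °C
Reagents that add atoms: carbon tetrachloride ClC(Cl)(Cl)Cl
Why: Appel chlorination turns C6 into a primary chloride that is inert to enolates, zerovalent nickel and zinc and is activated only in step 28.

Step 16
Reactants: 22 chloromethyl silyl ether
Product: 23 (4S,5S)-4-(chloromethyl)-5-(hydroxymethyl)dihydrofuran-2(3H)-one
Conditions: HF·pyridine, THF, 0 °C → rt
Reagents that add atoms: none
Why: Fluoride cleavage of the primary silyl ether frees the C9 hydroxyl.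

Step 17
Reactants: 23 chloromethyl hydroxymethyl lactone
Product: 25 methyl (3S)-4-chloro-3-[(2S)-oxiran-2-yl]butanoate, via tosylate 24 (not isolated)
Conditions: TsCl, Et3N, DMAP (cat.), CH2Cl2, 0 °C; then K2CO3, MeOH, 0 °C
Reagents that add atoms: 4-methylbenzenesulfonyl chloride Cc1ccc(cc1)S(=O)(=O)Cl (kept only in 24); methanol CO
Why: Methanolysis of the lactone releases the C8 alkoxide, which displaces the C9 tosylate (3-exo-tet) to give the epoxy ester with C8 unchanged.

**Part E – assembly and end game**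

Step 18
Reactants: 13 lower lactone; 26 3-bromo-1-(trimethylsilyl)prop-1-yne
Product: 27 C11'-(3-trimethylsilylprop-2-ynyl) lactone
Conditions: LiN(i-Pr)2, THF, −78 °C; then 26, DMPU, −78 → −40 °C
Reagents that add atoms: none
Why: Lactone enolate alkylation (SN2) installs C13', C1 and C10; the configuration at C11' is of no consequence because the centre is enolised again.

Step 19
Reactants: 27 C11'-propargyl lactone; 18 (R,E)-nitroalkene
Product: 28 C11'-quaternary nitro lactone (3S,4R side chain)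
Conditions: LiN(i-Pr)2, THF, −78 °C; then 18, −78 °C; AcOH quench
Reagents that add atoms: none
Why: Michael addition of the tetrasubstituted lithium enolate to the nitroalkene takes place on the convex lactone face (anti to C6'), which places C3 correctly and leaves C13' on the concave face, while attack anti to the silyloxy group of the acceptor sets C3.

Step 20
Reactants: 28 nitro lactone
Product: 30 C2 dimethyl acetal, via aldehyde 29 (not isolated)
Conditions: aq. TiCl3, NH4OAc, THF, rt; then MeOSiMe3, Me3SiOTf (cat.), CH2Cl2, −78 °C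
Reagents that add atoms: water O (carbonyl oxygen of 29 only); methoxytrimethylsilane CO[Si](C)(C)C
Why: A reductive Nef reaction converts the primary nitro group into the C2 aldehyde, which is protected at once under aprotic Noyori acetalisation conditions so that the silyl ethers survive.

Step 21
Reactants: 30 C2 dimethyl acetal
Product: 31 terminal alkyne
Conditions: K2CO3, MeOH, 0 °C
Reagents that add atoms: none
Why: Base-mediated protiodesilylation frees the C10–H alkyne terminus.

Step 22
Reactants: 31 terminal alkyne; 25 epoxy ester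
Product: 33 alkyne-linked upper lactone, via hydroxy ester 32 (not isolated)
Conditions: LiN(i-Pr)2, THF, −78 °C; BF3·OEt2; then 25, −78 °C; aq. NH4Cl; toluene, 60 °C
Reagents that add atoms: none
Why: Yamaguchi–Hirao alkynylation opens the terminal epoxide at C9 to form C9–C10, and the γ-hydroxy ester lactonises to the trans-disubstituted upper lactone with C7 and C8 retained.

Step 23
Reactants: 33 alkyne-linked upper lactone
Product: 34 ynal
Conditions: Et3SiOTf, 2,4,6-collidine, CH2Cl2, 0 °C; then H2O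
Reagents that add atoms: water O
Why: Acetal cleavage through the collidinium intermediate (silyl triflate/collidine, then water) liberates the α-branched aldehyde under non-acidic conditions that spare the silyl ethers.

Step 24
Reactants: 34 ynal
Product: 35 spiro cyclopentanol with (E)-C1=C10 alkene
Conditions: Ni(cod)2 (10 mol %), Me2Zn (3 equiv), THF, 0 °C
Reagents that add atoms: dimethylzinc C[Zn]C
Why: Nickel-catalysed alkylative ynal cyclisation (Montgomery cyclisation) forms C1–C2 by oxidative cyclisation of zerovalent nickel with alkyne and aldehyde and then transfers methyl from zinc to C10 cis to C2, so the tetrasubstituted alkene arises as one isomer; the hydroxyl is expected trans to the C3 side chain.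

Step 25
Reactants: 35 spiro cyclopentanol
Product: 36 C2 TBS ether
Conditions: t-BuMe2SiOTf, 2,6-lutidine, CH2Cl2, −78 → 0 °C
Reagents that add atoms: tert-butyldimethylsilyl trifluoromethanesulfonate CC(C)(C)[Si](C)(C)OS(=O)(=O)C(F)(F)F
Why: Silyl triflate silylation protects the hindered secondary alcohol that becomes the C2 acetate.

Step 26
Reactants: 36 C2 TBS ether
Product: 38 C3 acetyl cyclopentane, via C4 carbinol 37 (not isolated)
Conditions: PPTS (cat.), MeOH/CH2Cl2, 0 °C; then Dess–Martin periodinane, NaHCO3, CH2Cl2, rt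
Reagents that add atoms: none
Why: Solvolysis removes the secondary TES ether faster than the TBS ethers and the tertiary TES ether, and Dess–Martin oxidation then gives the C4 methyl ketone.

Step 27
Reactants: 38 C3 acetyl cyclopentane
Product: 39 C4=C5 1,1-dibromoalkene
Conditions: CBr4, P(Oi-Pr)3, CH2Cl2, 0 °C → rt
Reagents that add atoms: carbon tetrabromide BrC(Br)(Br)Br
Why: Ramirez-type dibromoolefination (phosphite variant of the Corey–Fuchs first stage) converts the methyl ketone into the dibromoalkene that supplies C5 and both bromine atoms.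

Step 28
Reactants: 39 dibromoalkene chloride
Product: 40 C6 iodide
Conditions: NaI, 2-butanone, 80 °C
Reagents that add atoms: sodium iodide [Na+].[I-]
Why: Finkelstein exchange activates C6 only now, after all steps that would not tolerate an alkyl iodide.

Step 29
Reactants: 40 C6 iodide
Product: 42 bridged cyclodeca-1(10),4-diene vinyl bromide, via alkylzinc iodide 41 (not isolated)
Conditions: Zn dust (activated with BrCH2CH2Br and Me3SiCl), LiCl, THF, 30 °C; then syringe-pump addition to Pd2(dba)3 (5 mol %), DPEphos (10 mol %), THF, 50 °C, final 1 mM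
Reagents that add atoms: zinc [Zn] (kept only in 41)
Why: Zinc insertion into the primary C–I bond and intramolecular Negishi coupling close the ten-membered ring at C5–C6; zerovalent palladium is expected to insert into the C–Br bond trans to the bulky C3 substituent (trans-selective monoalkylation of 1,1-dibromoalkenes), leaving bromine on C5.

Step 30
Reactants: 42 bridged cyclodeca-1(10),4-diene vinyl bromide
Product: 45 hexacyclic core lacking the C11=C13 methylene, via C5 vinyl radical 43 (not isolated), via C10 radical 44 (not isolated)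
Conditions: Bu3SnH (1.3 equiv) and AIBN (0.2 equiv) added over 6 h to 42 in benzene (5 mM), 80 °C
Reagents that add atoms: none
Why: Proposed new method: bromine abstraction by the stannyl radical gives the σ-vinyl radical at C5, which inverts rapidly and adds across the ten-membered ring to C1 of the tetrasubstituted C1=C10 alkene, after which the tertiary C10 radical takes hydrogen from Bu3SnH; the closest known reaction types are 5-exo cyclisations of vinyl radicals and transannular radical cyclisations of medium rings. The new bond closes the norbornene cyclopentene in a 5-exo-trig mode (ring C1–C2–C3–C4–C5 with C4=C5 inside it) and, being transannular, divides the ten-membered ring so that the cycloheptane C1–C5–C6–C7–C8–C9–C10 arises at the same time. C1 is fixed by geometry because C3 holds the vinyl unit on the only face of the cyclopentane from which C1 can be reached, whereas C10 depends on hydrogen transfer to the radical face anti to the C2 silyloxy bridge (syn to C13'). The step needs 5-exo rather than 6-endo attack, favoured by the one-carbon C2 tether, and a single radical acceptor, secured by carrying the upper lactone without its exocyclic methylene and by keeping the stannane concentration low.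

Step 31
Reactants: 45 hexacyclic core
Product: 48 α-methylene lactone tris-silyl ether, via Mannich base 46 (not isolated), via ammonium iodide 47 (not isolated)
Conditions: LiN(i-Pr)2, THF, −78 °C; Me2N=CH2 iodide, −78 → 0 °C; MeI, MeOH, rt; NaHCO3, CH2Cl2/H2O
Reagents that add atoms: N,N-dimethylmethyleneiminium iodide C[N+](C)=C.[I-]; iodomethane CI (kept only in 47)
Why: Mannich reaction of the only enolisable lactone with Eschenmoser's salt, quaternisation and Hofmann-type elimination install the C11=C13 methylene.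

Step 32
Reactants: 48 α-methylene lactone tris-silyl ether
Product: 49 triol
Conditions: HF·pyridine, pyridine, THF, 0 °C → rt
Reagents that add atoms: none
Why: Buffered fluoride desilylation removes the primary and secondary TBS ethers and the tertiary TES ether without harming the α-methylene lactone or the tertiary allylic alcohol.

Step 33
Reactants: 49 triol
Product: 50 CNP0257312.1
Conditions: Ac2O (2.5 equiv), pyridine, DMAP (cat.), CH2Cl2, 0 °C
Reagents that add atoms: acetic anhydride CC(=O)OC(C)=O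
Why: DMAP-catalysed acetylation esterifies the primary C1' and secondary C2 hydroxyls, while the tertiary C10' alcohol should not react under these conditions.

**Compound list**

1 | (R)-citronellic acid | C[C@H](CCC=C(C)C)CC(=O)O | starting material
2 | (3R)-6-hydroxy-3-methylhexanoic acid | OC(=O)C[C@H](C)CCCO | intermediate
3 | (4R)-7-hydroxy-4-methylheptan-2-one | CC(=O)C[C@H](C)CCCO | intermediate
4 | (4R)-7-(TBS-oxy)-4-methylheptan-2-one | CC(=O)C[C@H](C)CCCO[Si](C)(C)C(C)(C)C | intermediate
5 | (5R)-5-[(1R,2S,5R)-menthyloxy]furan-2(5H)-one | O=C1C=C[C@H](O[C@@H]2C[C@H](C)CC[C@H]2C(C)C)O1 | starting material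
6 | 1,3-dithiane | C1CSCSC1 | starting material
7 | (4R,5R)-4-(1,3-dithian-2-yl)-5-[(1R,2S,5R)-menthyloxy]dihydrofuran-2(3H)-one (trans) | C1C(=O)O[C@@H](O[C@@H]2C[C@H](C)CC[C@H]2C(C)C)[C@@H]1C3SCCCS3 | intermediate
8 | kinetic trimethylsilyl enol ether of 4 (2-silyloxy-1-ene) | C=C(O[Si](C)(C)C)C[C@H](C)CCCO[Si](C)(C)C(C)(C)C | intermediate
9 | (4R,5S)-4-(1,3-dithian-2-yl)-5-[(4R)-7-(TBS-oxy)-4-methyl-2-oxoheptyl]dihydrofuran-2(3H)-one (trans) | C1C(=O)O[C@@H](CC(=O)C[C@H](C)CCCO[Si](C)(C)C(C)(C)C)[C@@H]1C2SCCCS2 | intermediate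
10 | (2S,3R)-2-[(4R)-7-(TBS-oxy)-4-methyl-2-oxoheptyl]-5-oxotetrahydrofuran-3-carbaldehyde | C1C(=O)O[C@@H](CC(=O)C[C@H](C)CCCO[Si](C)(C)C(C)(C)C)[C@@H]1C=O | intermediate
11 | cis-fused enone lactone, (3aR,7aS)-5-[(2R)-5-(TBS-oxy)pentan-2-yl]-3,3a,7,7a-tetrahydro-1-benzofuran-2,6-dione | C1C(=O)O[C@H]2CC(=O)C([C@H](C)CCCO[Si](C)(C)C(C)(C)C)=C[C@H]21 | intermediate
12 | (3aR,6R,7aS)-6-hydroxy-6-methyl-5-[(2R)-5-(TBS-oxy)pentan-2-yl]-3a,6,7,7a-tetrahydro-1-benzofuran-2(3H)-one | C1C(=O)O[C@H]2C[C@@](C)(O)C([C@H](C)CCCO[Si](C)(C)C(C)(C)C)=C[C@H]21 | intermediate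
13 | lower lactone, C10' triethylsilyl ether of 12 | C1C(=O)O[C@H]2C[C@@](C)(O[Si](CC)(CC)CC)C([C@H](C)CCCO[Si](C)(C)C(C)(C)C)=C[C@H]21 | intermediate
14 | methyl (R)-lactate | C[C@@H](O)C(=O)OC | starting material
15 | methyl (R)-2-(TES-oxy)propanoate | C[C@@H](O[Si](CC)(CC)CC)C(=O)OC | intermediate
16 | (R)-2-(TES-oxy)propanal | C[C@@H](O[Si](CC)(CC)CC)C=O | intermediate
17 | (3R)-1-nitro-3-(TES-oxy)butan-2-ol (C2 epimers) | C[C@@H](O[Si](CC)(CC)CC)C(O)C[N+](=O)[O-] | intermediate
18 | (R,E)-triethyl[(4-nitrobut-3-en-2-yl)oxy]silane | C[C@@H](O[Si](CC)(CC)CC)/C=C/[N+](=O)[O-] | intermediate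
19 | (S)-5-(hydroxymethyl)furan-2(5H)-one | O=C1C=C[C@@H](CO)O1 | starting material
20 | (S)-5-[(TBS-oxy)methyl]furan-2(5H)-one | O=C1C=C[C@@H](CO[Si](C)(C)C(C)(C)C)O1 | intermediate
21 | (4R,5S)-4-(hydroxymethyl)-5-[(TBS-oxy)methyl]dihydrofuran-2(3H)-one | OC[C@H]1CC(=O)O[C@@H]1CO[Si](C)(C)C(C)(C)C | intermediate
22 | (4S,5S)-4-(chloromethyl)-5-[(TBS-oxy)methyl]dihydrofuran-2(3H)-one | ClC[C@H]1CC(=O)O[C@@H]1CO[Si](C)(C)C(C)(C)C | intermediate
23 | (4S,5S)-4-(chloromethyl)-5-(hydroxymethyl)dihydrofuran-2(3H)-one | ClC[C@H]1CC(=O)O[C@@H]1CO | intermediate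
24 | C9 tosylate of 23 | ClC[C@H]1CC(=O)O[C@@H]1COS(=O)(=O)c2ccc(C)cc2 | intermediate
25 | methyl (3S)-4-chloro-3-[(2S)-oxiran-2-yl]butanoate | COC(=O)C[C@H](CCl)[C@H]1CO1 | intermediate
26 | 3-bromo-1-(trimethylsilyl)prop-1-yne | C[Si](C)(C)C#CCBr | starting material
27 | 13 bearing a 3-trimethylsilylprop-2-ynyl group at C11' on the convex face (anti to C6') | C[Si](C)(C)C#CC[C@@H]1C(=O)O[C@H]2C[C@@](C)(O[Si](CC)(CC)CC)C([C@H](C)CCCO[Si](C)(C)C(C)(C)C)=C[C@H]21 | intermediate
28 | C11'-quaternary lactone: C13' propargyl arm syn to C6', side chain (3S)-CH(CH2NO2)–(4R)-CH(OTES)CH3 anti to C6' | C[Si](C)(C)C#CC[C@]5(C(=O)O[C@H]6C[C@@](C)(O[Si](CC)(CC)CC)C([C@H](C)CCCO[Si](C)(C)C(C)(C)C)=C[C@H]65)[C@@H](C[N+](=O)[O-])[C@@H](C)O[Si](CC)(CC)CC | intermediate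
29 | C2 aldehyde corresponding to 28 (CH2NO2 replaced by CHO) | C[Si](C)(C)C#CC[C@]5(C(=O)O[C@H]6C[C@@](C)(O[Si](CC)(CC)CC)C([C@H](C)CCCO[Si](C)(C)C(C)(C)C)=C[C@H]65)[C@@H](C=O)[C@@H](C)O[Si](CC)(CC)CC | intermediate
30 | C2 dimethyl acetal of 29 | C[Si](C)(C)C#CC[C@]5(C(=O)O[C@H]6C[C@@](C)(O[Si](CC)(CC)CC)C([C@H](C)CCCO[Si](C)(C)C(C)(C)C)=C[C@H]65)[C@@H](C(OC)OC)[C@@H](C)O[Si](CC)(CC)CC | intermediate
31 | terminal alkyne (C10–H) from 30 | C#CC[C@]5(C(=O)O[C@H]6C[C@@](C)(O[Si](CC)(CC)CC)C([C@H](C)CCCO[Si](C)(C)C(C)(C)C)=C[C@H]65)[C@@H](C(OC)OC)[C@@H](C)O[Si](CC)(CC)CC | intermediate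
32 | hydroxy ester: 31 joined at C10 to C9 of 25, C8 hydroxyl free | COC(=O)C[C@H](CCl)[C@H](O)CC#CC[C@]5(C(=O)O[C@H]6C[C@@](C)(O[Si](CC)(CC)CC)C([C@H](C)CCCO[Si](C)(C)C(C)(C)C)=C[C@H]65)[C@@H](C(OC)OC)[C@@H](C)O[Si](CC)(CC)CC | intermediate
33 | trans upper lactone (C7 chloromethyl, C8 linked through C9 to the alkyne), C2 acetal | ClC[C@H]1CC(=O)O[C@@H]1CC#CC[C@]5(C(=O)O[C@H]6C[C@@](C)(O[Si](CC)(CC)CC)C([C@H](C)CCCO[Si](C)(C)C(C)(C)C)=C[C@H]65)[C@@H](C(OC)OC)[C@@H](C)O[Si](CC)(CC)CC | intermediate
34 | ynal (C2 aldehyde of 33) | ClC[C@H]1CC(=O)O[C@@H]1CC#CC[C@]5(C(=O)O[C@H]6C[C@@](C)(O[Si](CC)(CC)CC)C([C@H](C)CCCO[Si](C)(C)C(C)(C)C)=C[C@H]65)[C@@H](C=O)[C@@H](C)O[Si](CC)(CC)CC | intermediate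
35 | spiro cyclopentanol: C1–C2 formed, (E)-C1=C10 with methyl cis to C2, C2 hydroxyl trans to the C3 side chain | C/C(C[C@H]1OC(=O)C[C@@H]1CCl)=C2/C[C@]5(C(=O)O[C@H]6C[C@@](C)(O[Si](CC)(CC)CC)C([C@H](C)CCCO[Si](C)(C)C(C)(C)C)=C[C@H]65)[C@H]([C@@H](C)O[Si](CC)(CC)CC)[C@H]2O | intermediate
36 | C2 TBS ether of 35 | C/C(C[C@H]1OC(=O)C[C@@H]1CCl)=C2/C[C@]5(C(=O)O[C@H]6C[C@@](C)(O[Si](CC)(CC)CC)C([C@H](C)CCCO[Si](C)(C)C(C)(C)C)=C[C@H]65)[C@H]([C@@H](C)O[Si](CC)(CC)CC)[C@H]2O[Si](C)(C)C(C)(C)C | intermediate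
37 | C4 carbinol from 36 | C/C(C[C@H]1OC(=O)C[C@@H]1CCl)=C2/C[C@]5(C(=O)O[C@H]6C[C@@](C)(O[Si](CC)(CC)CC)C([C@H](C)CCCO[Si](C)(C)C(C)(C)C)=C[C@H]65)[C@H]([C@@H](C)O)[C@H]2O[Si](C)(C)C(C)(C)C | intermediate
38 | C3 acetyl cyclopentane (C4 ketone) | C/C(C[C@H]1OC(=O)C[C@@H]1CCl)=C2/C[C@]5(C(=O)O[C@H]6C[C@@](C)(O[Si](CC)(CC)CC)C([C@H](C)CCCO[Si](C)(C)C(C)(C)C)=C[C@H]65)[C@H](C(C)=O)[C@H]2O[Si](C)(C)C(C)(C)C | intermediate
39 | C4=C5 1,1-dibromoalkene | C/C(C[C@H]1OC(=O)C[C@@H]1CCl)=C2/C[C@]5(C(=O)O[C@H]6C[C@@](C)(O[Si](CC)(CC)CC)C([C@H](C)CCCO[Si](C)(C)C(C)(C)C)=C[C@H]65)[C@H](C(C)=C(Br)Br)[C@H]2O[Si](C)(C)C(C)(C)C | intermediate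
40 | C6 iodide of 39 | C/C(C[C@H]1OC(=O)C[C@@H]1CI)=C2/C[C@]5(C(=O)O[C@H]6C[C@@](C)(O[Si](CC)(CC)CC)C([C@H](C)CCCO[Si](C)(C)C(C)(C)C)=C[C@H]65)[C@H](C(C)=C(Br)Br)[C@H]2O[Si](C)(C)C(C)(C)C | intermediate
41 | C6 alkylzinc iodide of 40 | C/C(C[C@H]1OC(=O)C[C@@H]1C[Zn]I)=C2/C[C@]5(C(=O)O[C@H]6C[C@@](C)(O[Si](CC)(CC)CC)C([C@H](C)CCCO[Si](C)(C)C(C)(C)C)=C[C@H]65)[C@H](C(C)=C(Br)Br)[C@H]2O[Si](C)(C)C(C)(C)C | intermediate
42 | bridged cyclodeca-1(10),4-diene vinyl bromide (C5–C6 formed, C6 trans to C3, Br on C5) | C/C1=C2/C[C@]5(C(=O)O[C@H]6C[C@@](C)(O[Si](CC)(CC)CC)C([C@H](C)CCCO[Si](C)(C)C(C)(C)C)=C[C@H]65)[C@H](/C(C)=C(Br)/C[C@H]7CC(=O)O[C@@H]7C1)[C@H]2O[Si](C)(C)C(C)(C)C | intermediate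
43 | C5 vinyl radical of 42 | C/C1=C2/C[C@]5(C(=O)O[C@H]6C[C@@](C)(O[Si](CC)(CC)CC)C([C@H](C)CCCO[Si](C)(C)C(C)(C)C)=C[C@H]65)[C@H](C(C)=[C]C[C@H]7CC(=O)O[C@@H]7C1)[C@H]2O[Si](C)(C)C(C)(C)C | intermediate
44 | C10 tertiary radical after C1–C5 closure | C1C(=O)O[C@@H]2C[C](C)[C@]34C[C@]5(C(=O)O[C@H]6C[C@@](C)(O[Si](CC)(CC)CC)C([C@H](C)CCCO[Si](C)(C)C(C)(C)C)=C[C@H]65)[C@H](C(C)=C3C[C@@H]12)[C@H]4O[Si](C)(C)C(C)(C)C | intermediate
45 | hexacyclic core lacking the C11=C13 methylene (C1–C5 formed, C10 as in the target) | C1C(=O)O[C@@H]2C[C@@H](C)[C@]34C[C@]5(C(=O)O[C@H]6C[C@@](C)(O[Si](CC)(CC)CC)C([C@H](C)CCCO[Si](C)(C)C(C)(C)C)=C[C@H]65)[C@H](C(C)=C3C[C@@H]12)[C@H]4O[Si](C)(C)C(C)(C)C | intermediate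
46 | C11 dimethylaminomethyl derivative of 45 (C11 configuration not controlled) | CN(C)CC1C(=O)O[C@@H]2C[C@@H](C)[C@]34C[C@]5(C(=O)O[C@H]6C[C@@](C)(O[Si](CC)(CC)CC)C([C@H](C)CCCO[Si](C)(C)C(C)(C)C)=C[C@H]65)[C@H](C(C)=C3C[C@@H]12)[C@H]4O[Si](C)(C)C(C)(C)C | intermediate
47 | trimethylammonium iodide of 46 | C[N+](C)(C)CC1C(=O)O[C@@H]2C[C@@H](C)[C@]34C[C@]5(C(=O)O[C@H]6C[C@@](C)(O[Si](CC)(CC)CC)C([C@H](C)CCCO[Si](C)(C)C(C)(C)C)=C[C@H]65)[C@H](C(C)=C3C[C@@H]12)[C@H]4O[Si](C)(C)C(C)(C)C.[I-] | intermediate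
48 | α-methylene lactone tris-silyl ether (C2 OTBS, C1' OTBS, C10' OTES) | C=C1C(=O)O[C@@H]2C[C@@H](C)[C@]34C[C@]5(C(=O)O[C@H]6C[C@@](C)(O[Si](CC)(CC)CC)C([C@H](C)CCCO[Si](C)(C)C(C)(C)C)=C[C@H]65)[C@H](C(C)=C3C[C@@H]12)[C@H]4O[Si](C)(C)C(C)(C)C | intermediate
49 | triol (C2, C1' and C10' hydroxyls free) | C=C1C(=O)O[C@@H]2C[C@@H](C)[C@]34C[C@]5(C(=O)O[C@H]6C[C@@](C)(O)C([C@H](C)CCCO)=C[C@H]65)[C@H](C(C)=C3C[C@@H]12)[C@H]4O | intermediate
50 | CNP0257312.1 | C=C1C(=O)O[C@@H]2C[C@@H](C)[C@]34C[C@]5(C(=O)O[C@H]6C[C@@](C)(O)C([C@H](C)CCCOC(C)=O)=C[C@H]65)[C@H](C(C)=C3C[C@@H]12)[C@H]4OC(C)=O | target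

**Count**
Total steps: 33. Longest linear sequence: 24 steps (1–3, 5–9, 18–33).

**Steps most likely to fail**

Step 30 (proposed new method). The vinyl radical may be reduced before it cyclises, close 6-endo at C10, or rearrange through a cyclopropylcarbinyl radical; hydrogen may also be delivered to the wrong face of the C10 radical, which is the least secure point of the route. The fallback uses known chemistry and sets out from 42. An intramolecular Mizoroki–Heck reaction (Pd(OAc)2, P(o-tol)3, Ag2CO3, MeCN, 80 °C) forms the same C1–C5 bond by 5-exo syn-carbopalladation. β-Hydride elimination toward the freely rotating methyl group should give the C10 exocyclic-methylene hexacycle F1. Its 1,1-disubstituted alkene is then reduced selectively with diimide (TsNHNH2, NaOAc, DME/H2O, 80 °C), and the route is rejoined at 45.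

Step 29. Oligomerisation by intermolecular coupling, protonation of the organozinc, or reaction at both C–Br bonds may outrun closure of the strained ten-membered ring. The fallback sets out from 40. Copper-catalysed borylation (B2pin2, CuI, PPh3, LiOMe, DMF, rt) should give the primary pinacol boronate F2. This is cyclised by Suzuki–Miyaura coupling with slow release of the boronate (Pd(OAc)2, RuPhos, K3PO4, toluene/H2O, 80 °C, syringe pump), and the route is rejoined at 42.

Step 20. Hydrolysis at the hindered nitronate may stall, the α-branched aldehyde may epimerise at C3, or the secondary TES ether may be lost in the aqueous titanium medium. The fallback sets out from 28. Reduction of the nitro group with SnCl2·2H2O, PhSH and Et3N in MeCN should stop at the C2 aldoxime F3. Transoximation with glyoxylic acid (NaOAc, THF/H2O) then gives the aldehyde, and the route is rejoined at 29, which is acetalised as in step 20.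

**Further compounds**

F1 | step 30 | C10 exocyclic-methylene hexacycle (45 with C10=CH2 in place of C10–H/CH3) | C1C(=O)O[C@@H]2CC(=C)[C@]34C[C@]5(C(=O)O[C@H]6C[C@@](C)(O[Si](CC)(CC)CC)C([C@H](C)CCCO[Si](C)(C)C(C)(C)C)=C[C@H]65)[C@H](C(C)=C3C[C@@H]12)[C@H]4O[Si](C)(C)C(C)(C)C
F2 | step 29 | C6 pinacol boronate (40 with Bpin in place of iodine) | C/C(C[C@H]1OC(=O)C[C@@H]1CB2OC(C)(C)C(C)(C)O2)=C3/C[C@]5(C(=O)O[C@H]6C[C@@](C)(O[Si](CC)(CC)CC)C([C@H](C)CCCO[Si](C)(C)C(C)(C)C)=C[C@H]65)[C@H](C(C)=C(Br)Br)[C@H]3O[Si](C)(C)C(C)(C)C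
F3 | step 20 | C2 aldoxime (28 with CH=NOH in place of CH2NO2) | C[Si](C)(C)C#CC[C@]5(C(=O)O[C@H]6C[C@@](C)(O[Si](CC)(CC)CC)C([C@H](C)CCCO[Si](C)(C)C(C)(C)C)=C[C@H]65)[C@@H](C=NO)[C@@H](C)O[Si](CC)(CC)CC
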